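**Retrosynthetic overview**
- The target comes from Z-selective semi-reduction of both alkynes of a 20-membered bis-enyne diolide, itself closed by head-to-tail Sonogashira cyclodimerisation of an alkynyl (Z)-3-iodo-2-methylacrylate.
- That ester is cut at the C–O bond into a hydroxy-alkyne carrying both stereocentres and (Z)-3-iodo-2-methylacrylic acid (from propargyl alcohol by anti-carbomagnesiation/iodination, then oxidation).
- The hydroxy-alkyne comes from a palladium-catalysed conjunctive coupling (1,2-boronate shift) of a secondary boronic ester, vinyllithium and 5-bromooxazole, which sets the carbinol centre.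
- The secondary boronic ester comes from a sparteine-mediated lithiation–borylation (1,2-boronate shift with methyl migration) of a carbamate assembled from 1-(trimethylsilyl)propyne and ethylene oxide, which sets the methyl centre.
- Rings: the oxazole is bought intact; the only ring formed is the 20-membered diolide, closed in step 7.

Assumption: (Sp,Sp)-MandyPhos is taken to give the (2R) boronate 11 by analogy with the parent vinylboron ate complexes; if it gives the (2S) epimer, the (Rp,Rp) ligand is used instead.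

**Step 1**
Reactants: 1 trimethyl(prop-1-yn-1-yl)silane; 2 oxirane (ethylene oxide)
Product: 5 5-(trimethylsilyl)pent-4-yn-1-yl N,N-diisopropylcarbamate, via propargyllithium 3 (not isolated), via lithium alkoxide 4 (not isolated)
Conditions: n-BuLi, THF, –78 → –20 °C; 2 (THF solution), –78 °C → rt; then i-Pr2NC(O)Cl, reflux
Reagents that add atoms: N,N-diisopropylcarbamoyl chloride, CC(C)N(C(C)C)C(Cl)=O
Why: Propargylic lithiation of 1 (the silyl group blocks the allenyl terminus), SN2 opening of the epoxide and O-carbamoylation of the resulting lithium alkoxide run in one pot and create no stereocentre.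

**Step 2**
Reactants: 5 5-(trimethylsilyl)pent-4-yn-1-yl N,N-diisopropylcarbamate
Product: 8 4,4,5,5-tetramethyl-2-[(2R)-6-(trimethylsilyl)hex-5-yn-2-yl]-1,3,2-dioxaborolane, via lithiated carbamate 6 (not isolated), via boron ate complex 7 (not isolated)
Conditions: s-BuLi, (+)-sparteine, Et2O, –78 °C, 5 h; MeBpin, –78 °C, 1 h; MgBr2·OEt2, reflux, 16 h
Reagents that add atoms: 2,4,4,5,5-pentamethyl-1,3,2-dioxaborolane (MeBpin), CB1OC(C)(C)C(C)(C)O1
Why: Hoppe asymmetric deprotonation with (+)-sparteine gives the configurationally stable (R)-α-lithio carbamate, which is borylated with retention and then undergoes the stereoinvertive 1,2-metallate rearrangement of the Aggarwal lithiation–borylation (methyl migrates from boron to carbon, carbamate leaves), setting the methyl-bearing centre as (R).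

**Step 3**
Reactants: 8 4,4,5,5-tetramethyl-2-[(2R)-6-(trimethylsilyl)hex-5-yn-2-yl]-1,3,2-dioxaborolane; 9 5-bromo-1,3-oxazole
Product: 13 (2R,3R)-3-methyl-1-(1,3-oxazol-5-yl)hept-6-yn-2-ol, via vinyl ate complex 10 (not isolated), via secondary boronate 11 (not isolated), via silyl alkynol 12 (not isolated)
Conditions: vinyllithium (halide-free stock solution), THF, 0 °C → rt; Pd(OAc)2 (3 mol %), (Sp,Sp)-MandyPhos (3.6 mol %), 9, KOTf, THF, 60 °C, 14 h; then 3 M NaOH, 30 % H2O2, THF/MeOH, 0 °C → rt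
Reagents that add atoms: vinyllithium, [Li]C=C; hydrogen peroxide, OO
Why: Proposed new method: oxidative addition of 5-bromooxazole to zerovalent palladium gives, after bromide abstraction by KOTf, a cationic divalent oxazolyl–palladium species that binds the vinyl group of ate complex 10 and triggers an anti 1,2-shift of the α-stereogenic secondary alkyl group from boron to the α-carbon (retention at the migrating carbon) while palladium bonds to the β-carbon, and reductive elimination then forms the CH2–C5(oxazole) bond with the MandyPhos ligand fixing the new C–B centre as (R) before stereoretentive oxidation and hydroxide cleavage of the alkynyl silane; the closest known reaction is the MandyPhos–palladium conjunctive cross-coupling of vinylboron ate complexes with aryl and alkenyl triflates or halides, which has not been shown for an azol-5-yl bromide with a free C2–H and a Lewis-basic nitrogen, nor for a chiral secondary alkyl migrating group where the catalyst must override substrate bias.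

**Step 4**
Reactants: 14 prop-2-yn-1-ol
Product: 16 (2Z)-3-iodo-2-methylprop-2-en-1-ol, via magnesium chelate 15 (not isolated)
Conditions: MeMgBr (3 equiv), CuI (10 mol %), THF, –10 °C → rt; then I2, –10 °C → rt
Reagents that add atoms: methylmagnesium bromide, C[Mg]Br; iodine, II
Why: The alkoxide-directed, copper-catalysed anti-carbomagnesiation of propargyl alcohol places methyl on the internal carbon and magnesium cis to the CH2O group in a five-membered chelate, and iodinolysis with retention gives only the Z vinyl iodide.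

**Step 5**
Reactants: 16 (2Z)-3-iodo-2-methylprop-2-en-1-ol
Product: 18 (2Z)-3-iodo-2-methylprop-2-enoic acid, via enal 17 (not isolated)
Conditions: TEMPO (20 mol %), PhI(OAc)2 (2.4 equiv), MeCN/H2O 1:1, rt
Reagents that add atoms: water, O
Why: The oxoammonium oxidation in aqueous acetonitrile takes the allylic alcohol through the enal and its hydrate to the acid under near-neutral conditions that leave the vinyl iodide and its Z geometry untouched.

**Step 6**
Reactants: 13 (2R,3R)-3-methyl-1-(1,3-oxazol-5-yl)hept-6-yn-2-ol; 18 (2Z)-3-iodo-2-methylprop-2-enoic acid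
Product: 20 (2R,3R)-3-methyl-1-(1,3-oxazol-5-yl)hept-6-yn-2-yl (2Z)-3-iodo-2-methylprop-2-enoate, via acid chloride 19 (not isolated)
Conditions: 18, 1-chloro-N,N,2-trimethylprop-1-en-1-amine, CH2Cl2, 0 °C, 1 h; then 13, pyridine, 0 °C → rt
Reagents that add atoms: none
Why: Neutral acid chloride formation with the Ghosez reagent and DMAP-free O-acylation avoid the addition–elimination pathway that isomerises Z β-iodoacrylates, and acylation at oxygen leaves both stereocentres unchanged.

**Step 7**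
Reactants: 20 (2R,3R)-3-methyl-1-(1,3-oxazol-5-yl)hept-6-yn-2-yl (2Z)-3-iodo-2-methylprop-2-enoate (two molecules)
Product: 22 (3Z,9R,10R,13Z,19R,20R)-3,9,13,19-tetramethyl-10,20-bis(1,3-oxazol-5-ylmethyl)-1,11-dioxacycloicosa-3,13-diene-5,15-diyne-2,12-dione, via linear dimer 21 (not isolated)
Conditions: Pd(PPh3)4 (10 mol %), CuI (20 mol %), i-Pr2NH, degassed THF, 3 mM (slow addition of 20), rt
Reagents that add atoms: none
Why: Sonogashira coupling of a Z β-iodoacrylate runs at room temperature with retention of geometry, and because closure of the monomer would need a strained ten-membered cyclic enyne, the head-to-tail dimer 21 forms first and then closes to the 20-membered ring.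

**Step 8**
Reactants: 22 (3Z,9R,10R,13Z,19R,20R)-3,9,13,19-tetramethyl-10,20-bis(1,3-oxazol-5-ylmethyl)-1,11-dioxacycloicosa-3,13-diene-5,15-diyne-2,12-dione
Product: 24 (3Z,5Z,9R,10R,13Z,15Z,19R,20R)-3,9,13,19-tetramethyl-10,20-bis(1,3-oxazol-5-ylmethyl)-1,11-dioxacycloicosa-3,5,13,15-tetraene-2,12-dione, via mono-reduced macrocycle 23 (not isolated)
Conditions: Zn dust activated with Cu(OAc)2 and AgNO3, MeOH/H2O 1:1, 40 °C
Reagents that add atoms: none
Why: The Boland reduction with copper/silver-activated zinc cis-reduces only conjugated alkynes, giving both 4Z alkenes without over-reduction and without touching the enoates, esters or oxazoles.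

**Compound list**
1 | trimethyl(prop-1-yn-1-yl)silane | CC#C[Si](C)(C)C | starting material
2 | oxirane (ethylene oxide) | C1CO1 | starting material
3 | [3-(trimethylsilyl)prop-2-yn-1-yl]lithium | [Li]CC#C[Si](C)(C)C | intermediate
4 | lithium 5-(trimethylsilyl)pent-4-yn-1-olate | [Li+].[O-]CCCC#C[Si](C)(C)C | intermediate
5 | 5-(trimethylsilyl)pent-4-yn-1-yl N,N-diisopropylcarbamate | CC(C)N(C(C)C)C(=O)OCCCC#C[Si](C)(C)C | intermediate
6 | (1R)-1-lithio-5-(trimethylsilyl)pent-4-yn-1-yl N,N-diisopropylcarbamate, (+)-sparteine complex | [Li][C@H](CCC#C[Si](C)(C)C)OC(=O)N(C(C)C)C(C)C | intermediate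
7 | lithium [(1R)-1-(N,N-diisopropylcarbamoyloxy)-5-(trimethylsilyl)pent-4-yn-1-yl](methyl)(pinacolato)borate | C[B-]1(OC(C)(C)C(C)(C)O1)[C@H](CCC#C[Si](C)(C)C)OC(=O)N(C(C)C)C(C)C.[Li+] | intermediate
8 | 4,4,5,5-tetramethyl-2-[(2R)-6-(trimethylsilyl)hex-5-yn-2-yl]-1,3,2-dioxaborolane | C[C@H](CCC#C[Si](C)(C)C)B1OC(C)(C)C(C)(C)O1 | intermediate
9 | 5-bromo-1,3-oxazole | Brc1cnco1 | starting material
10 | lithium ethenyl(pinacolato)[(2R)-6-(trimethylsilyl)hex-5-yn-2-yl]borate | C[C@H](CCC#C[Si](C)(C)C)[B-]1(C=C)OC(C)(C)C(C)(C)O1.[Li+] | intermediate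
11 | 4,4,5,5-tetramethyl-2-[(2R,3R)-3-methyl-1-(1,3-oxazol-5-yl)-7-(trimethylsilyl)hept-6-yn-2-yl]-1,3,2-dioxaborolane | C[Si](C)(C)C#CCC[C@@H](C)[C@@H](Cc1cnco1)B1OC(C)(C)C(C)(C)O1 | intermediate
12 | (2R,3R)-3-methyl-1-(1,3-oxazol-5-yl)-7-(trimethylsilyl)hept-6-yn-2-ol | C[Si](C)(C)C#CCC[C@@H](C)[C@@H](Cc1cnco1)O | intermediate
13 | (2R,3R)-3-methyl-1-(1,3-oxazol-5-yl)hept-6-yn-2-ol | C#CCC[C@@H](C)[C@@H](Cc1cnco1)O | intermediate
14 | prop-2-yn-1-ol | C#CCO | starting material
15 | 4-methyl-2,5-dihydro-1,2-oxamagnesole (cyclic alkenylmagnesium alkoxide) | CC1=C[Mg]OC1 | intermediate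
16 | (2Z)-3-iodo-2-methylprop-2-en-1-ol | OC/C(C)=C\I | intermediate
17 | (2Z)-3-iodo-2-methylprop-2-enal | O=C/C(C)=C\I | intermediate
18 | (2Z)-3-iodo-2-methylprop-2-enoic acid | OC(=O)/C(C)=C\I | intermediate
19 | (2Z)-3-iodo-2-methylprop-2-enoyl chloride | ClC(=O)/C(C)=C\I | intermediate
20 | (2R,3R)-3-methyl-1-(1,3-oxazol-5-yl)hept-6-yn-2-yl (2Z)-3-iodo-2-methylprop-2-enoate | C#CCC[C@@H](C)[C@@H](Cc1cnco1)OC(=O)/C(C)=C\I | intermediate
21 | (2R,3R)-3-methyl-1-(1,3-oxazol-5-yl)hept-6-yn-2-yl (2Z,8R,9R)-9-{[(2Z)-3-iodo-2-methylprop-2-enoyl]oxy}-2,8-dimethyl-10-(1,3-oxazol-5-yl)dec-2-en-4-ynoate | C#CCC[C@@H](C)[C@@H](Cc1cnco1)OC(=O)/C(C)=C\C#CCC[C@@H](C)[C@@H](Cc1cnco1)OC(=O)/C(C)=C\I | intermediate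
22 | (3Z,9R,10R,13Z,19R,20R)-3,9,13,19-tetramethyl-10,20-bis(1,3-oxazol-5-ylmethyl)-1,11-dioxacycloicosa-3,13-diene-5,15-diyne-2,12-dione | C/C1=C/C#CCC[C@@H](C)[C@@H](Cc2cnco2)OC(=O)/C(C)=C\C#CCC[C@@H](C)[C@@H](Cc2cnco2)OC1=O | intermediate
23 | (3Z,5Z,9R,10R,13Z,19R,20R)-3,9,13,19-tetramethyl-10,20-bis(1,3-oxazol-5-ylmethyl)-1,11-dioxacycloicosa-3,5,13-trien-15-yne-2,12-dione | C/C1=C/C=C\CC[C@@H](C)[C@@H](Cc2cnco2)OC(=O)/C(C)=C\C#CCC[C@@H](C)[C@@H](Cc2cnco2)OC1=O | intermediate
24 | (3Z,5Z,9R,10R,13Z,15Z,19R,20R)-3,9,13,19-tetramethyl-10,20-bis(1,3-oxazol-5-ylmethyl)-1,11-dioxacycloicosa-3,5,13,15-tetraene-2,12-dione | C/C1=C/C=C\CC[C@@H](C)[C@@H](Cc2cnco2)OC(=O)/C(C)=C\C=C/CC[C@@H](C)[C@@H](Cc2cnco2)OC1=O | target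

**Step count and risks**
Total steps: 8. Longest linear sequence: 6 (steps 1, 2, 3, 6, 7, 8).

Steps most likely to fail:

- **Step 3 (the proposed new conjunctive coupling).** The oxazolyl–palladium species may give direct Suzuki vinyl transfer, or the C2–H and nitrogen of the oxazole may interfere. The fallback uses known chemistry only, sets out from 8 and comes back at 13.
  - But-3-en-1-ol is carbamoylated (i-Pr2NC(O)Cl, Et3N, reflux) to but-3-en-1-yl N,N-diisopropylcarbamate F3.
  - F3 is lithiated with s-BuLi/(–)-sparteine, 8 is added and MgBr2·OEt2 at reflux drives a second, reagent-controlled lithiation–borylation to 4,4,5,5-tetramethyl-2-[(4R,5R)-5-methyl-9-(trimethylsilyl)non-1-en-8-yn-4-yl]-1,3,2-dioxaborolane F4.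
  - NaOH/H2O2 (THF, 0 °C) gives (4R,5R)-5-methyl-9-(trimethylsilyl)non-1-en-8-yn-4-ol F5.
  - TBSCl/imidazole gives tert-butyl(dimethyl){[(4R,5R)-5-methyl-9-(trimethylsilyl)non-1-en-8-yn-4-yl]oxy}silane F6.
  - OsO4 (cat.)/NaIO4/2,6-lutidine cleaves the terminal alkene to (3R,4R)-3-[(tert-butyldimethylsilyl)oxy]-4-methyl-8-(trimethylsilyl)oct-7-ynal F7.
  - A van Leusen reaction (TosMIC, K2CO3, MeOH, reflux, which also removes the alkynyl silane) builds the ring as 5-[(2R,3R)-2-[(tert-butyldimethylsilyl)oxy]-3-methylhept-6-yn-1-yl]-1,3-oxazole F8.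
  - TBAF then gives 13.

- **Step 7 (Sonogashira cyclodimerisation).** Open-chain oligomers may dominate. The fallback closes the ring at the two ester bonds instead, sets out from 13 and 18 and comes back at 22. Intermolecular Sonogashira coupling of 13 with 18 (Pd(PPh3)4, CuI, i-Pr2NH, THF, rt) gives (2Z,8R,9R)-9-hydroxy-2,8-dimethyl-10-(1,3-oxazol-5-yl)dec-2-en-4-ynoic acid F9. Yamaguchi cyclodimerisation of F9 (2,4,6-trichlorobenzoyl chloride, Et3N, THF; then DMAP, toluene, 5 mM) gives 22.

- **Step 2 (methyl migration in the lithiation–borylation).** Methyl is a poor migrating group, so yield or enantiomeric ratio may suffer. The fallback reverses the partners so that a primary alkyl group migrates; it sets out from 1 and comes back at 8.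
  - Lithiated 1 (as in step 1) is quenched with 2-(iodomethyl)-4,4,5,5-tetramethyl-1,3,2-dioxaborolane (Matteson-type homologation) to give 4,4,5,5-tetramethyl-2-[4-(trimethylsilyl)but-3-yn-1-yl]-1,3,2-dioxaborolane F1.
  - Ethanol is carbamoylated to ethyl N,N-diisopropylcarbamate F2.
  - F2 is deprotonated with s-BuLi/(–)-sparteine in Et2O at –78 °C, F1 is added and MgBr2·OEt2 at reflux gives 8 directly (the (S)-carbenoid reacts with inversion).

**Further compounds**
F1 | step 2 | 4,4,5,5-tetramethyl-2-[4-(trimethylsilyl)but-3-yn-1-yl]-1,3,2-dioxaborolane | C[Si](C)(C)C#CCCB1OC(C)(C)C(C)(C)O1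
F2 | step 2 | ethyl N,N-diisopropylcarbamate | CCOC(=O)N(C(C)C)C(C)C
F3 | step 3 | but-3-en-1-yl N,N-diisopropylcarbamate | C=CCCOC(=O)N(C(C)C)C(C)C
F4 | step 3 | 4,4,5,5-tetramethyl-2-[(4R,5R)-5-methyl-9-(trimethylsilyl)non-1-en-8-yn-4-yl]-1,3,2-dioxaborolane | C[Si](C)(C)C#CCC[C@@H](C)[C@@H](CC=C)B1OC(C)(C)C(C)(C)O1
F5 | step 3 | (4R,5R)-5-methyl-9-(trimethylsilyl)non-1-en-8-yn-4-ol | C[Si](C)(C)C#CCC[C@@H](C)[C@@H](CC=C)O
F6 | step 3 | tert-butyl(dimethyl){[(4R,5R)-5-methyl-9-(trimethylsilyl)non-1-en-8-yn-4-yl]oxy}silane | C[Si](C)(C)C#CCC[C@@H](C)[C@@H](CC=C)O[Si](C)(C)C(C)(C)C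
F7 | step 3 | (3R,4R)-3-[(tert-butyldimethylsilyl)oxy]-4-methyl-8-(trimethylsilyl)oct-7-ynal | C[Si](C)(C)C#CCC[C@@H](C)[C@@H](CC=O)O[Si](C)(C)C(C)(C)C
F8 | step 3 | 5-[(2R,3R)-2-[(tert-butyldimethylsilyl)oxy]-3-methylhept-6-yn-1-yl]-1,3-oxazole | C#CCC[C@@H](C)[C@@H](Cc1cnco1)O[Si](C)(C)C(C)(C)C
F9 | step 7 | (2Z,8R,9R)-9-hydroxy-2,8-dimethyl-10-(1,3-oxazol-5-yl)dec-2-en-4-ynoic acid | OC(=O)/C(C)=C\C#CCC[C@@H](C)[C@@H](Cc1cnco1)O
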